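Start from late times and count backwards: in this scheme each forward exchange step spends one incoming ligand on one complex and frees one leaving ligand, so the exchanges standing in a flask late on can't outnumber the incoming ligand charged. Here are the flasks, the steps and the question.

all flasks: incoming ligand 0.300 M; time 80 min

| charge | starting complex |
|---|---|
| noon | 0.060 M |
| autumn | 0.20 M |
| spring | 0.60 M |
| winter | 2.0 M |

    leaving ligand + starting complex → side product B (k1 = 2.16 /M/h)
    starting complex + incoming ligand ⇌ leaving ligand + complex with one exchanged (K2 = 0.500, k2 = 15.2 /M/h)
    starting complex + complex with two exchanged → side product A (k3 = 1.14 /M/h)
    complex with two exchanged → over-reaction product (k4 = 0.538 /h)
    complex with one exchanged + incoming ligand ⇌ leaving ligand + complex with two exchanged (K5 = 0.14, k5 = 19.8 /M/h)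
    complex with two exchanged + incoming ligand ⇌ leaving ligand + complex with three exchanged (K6 = 1.41, k6 = 9.43 /M/h)

* [complex with two exchanged] at the end for noon, autumn, spring, winter, in this order
* the course of these numbers from the first flask to the last (hardly changes / falls all the way / rises, then falls / rises all the way / falls, then rises)

- in percentages every species weighs as the starting complex in it: one side product A counts as two
- "hardly changes" means that all values lie within two and a half points (for a concentration: within two and a half percent of the largest)
- run time (noon): 80 min

So you count turnovers. Take the winter flask first. Its exchange allowance, the incoming ligand charged per starting complex charged, which is the number of exchanges the charge can pay for each complex, is 0.150. That is less than one exchange per complex, so in winter the incoming ligand is the limiting reagent. The noon flask has an allowance of 5.00, which is more than the 3 exchanges the ladder can take, so there the count sets no ceiling and gives me no figure.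

For winter you can go one step further, working in fractions of the charge. Suppose the first two exchanges stand near equilibrium. Then the free ligands cancel: the fraction with two exchanged times the fraction of starting complex, over the square of the fraction with one exchanged, equals the second equilibrium constant over the first, 0.280. Put the whole allowance on the first rung, which leaves a fraction 0.850 as starting complex. The fraction with two exchanged is then 0.741 %, and on the winter charge that is 0.0148 M. This is my own reckoning. The fraction shrinks with the square of the allowance while the charge grows, so I commit to a row that rises and then falls, with winter near that figure.

The forecast gave 0.0058 M, 0.0097 M, 0.013 M and 0.007 M, a course that rises, then falls, holding that in the most concentrated flask “the ligand is the limiting reagent”. Its winter figure is lower than mine.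

The simulation gives 0.00587 M, 0.0103 M, 0.0140 M and 0.00539 M, a course that rises, then falls.

The winter value lies below my figure. With 0.96 % of the incoming ligand left at 80.0 min, the winter flask has paid, net, 0.149 exchanges per charged complex, which is nearly all of its allowance. The noon flask, with 72 % left, has paid 1.42 of its 5.00. The largest single effect on the winter figure is the back reaction of the first exchange, leaving ligand with complex with one exchanged, which gives incoming ligand back: in the run without it, the winter flask ends with 1.00 × 10⁻⁵ M of the complex with two exchanged instead of 0.00539 M.

Its constants were drawn at random within sensible limits; the result is computed.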